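**Plan**

- Retrosynthesis: the lactone C12–O6 bond, the C3 and C8 ester C–O bonds, the epoxide C–O bonds and the C3–H and C8–H bonds are cut back to a 3,8-diketone. Its two carbonyl carbons are then joined (the reverse of a glycol cleavage) to a cis-decalin-3,8-diol, which is cut at C4=C5 (metathesis), C3–C4 (vinyl-metal addition) and C6–C7 (aldol); ring B is traced to an anisole.
- Enabling feature (germacrane numbering): C3 and C8 face each other 1,6 across the ten-membered ring. A C3–C8 bond therefore gives a cis-fused decalin whose ring A (C3–C4–C5–C6–C7–C8) holds C4=C5 and whose ring B (C3–C2–C1–C10–C9–C8) holds C1=C10, both necessarily cis.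
- Forward: the arene of 4-methylanisole is ring B in masked form. An Evans aldol joins C6–C7, Birch reduction unmasks ring B, enol-ether oxidation and a Felkin-controlled vinyl addition build the cis ring-fusion diol, and metathesis closes ring A. Pb(OAc)4 then opens the decalin to the ten-membered ring; the esters, the epoxide and finally the lactone ring follow.
- Stereochemistry: C6 and C7 come from the (R)-benzyloxazolidinone aldol; C3 and C8 from two oxazaborolidine reductions with antipodal catalysts; C1 and C10 from a C8-hydroxyl-directed epoxidation. Both ring alkenes are Z because they are made inside six-membered rings. The ring-fusion centres only relay and are erased in the key step.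

Key step: step 16

Remark 1: atom numbers (C1–C15) are the germacrane numbers of the target (C14 = methyl on C10, C15 = CH2OH on C4, C11–C13 = lactone carbons) and are used for all intermediates.
Remark 2: the C8 (and hence C3) configuration written from the enol-ether oxidation onward is the one expected from attack anti to the silyloxy-bearing branch. Both centres become carbonyl carbons in the key step, so the other cis-diol would converge on the same diketone.

**Route**

Step 1
Reactants: 1 4-methylanisole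
Product: 3 2-(2-methoxy-5-methylphenyl)ethan-1-ol, via aryllithium 2 (not isolated)
Conditions: n-BuLi, TMEDA, Et2O, 0 to 23 °C; then ethylene oxide, −78 to 23 °C; H2O
Reagents that add atoms: ethylene oxide, C1CO1
Why: Directed ortho-metalation next to the methoxy group (para position blocked by the methyl group) followed by ring opening of the oxirane by the aryllithium attaches the two carbons that become C7 and C11.

Step 2
Reactants: 3 2-(2-methoxy-5-methylphenyl)ethan-1-ol
Product: 5 (2-methoxy-5-methylphenyl)acetic acid, via arylacetaldehyde 4 (not isolated)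
Conditions: TEMPO (cat.), PhI(OAc)2, MeCN–H2O, 23 °C
Reagents that add atoms: water, O
Why: Oxoammonium (TEMPO) oxidation of the primary alcohol proceeds through the aldehyde hydrate to the acid without any halogenating oxidant that could attack the electron-rich arene.

Step 3
Reactants: 5 (2-methoxy-5-methylphenyl)acetic acid; 6 (R)-4-benzyloxazolidin-2-one
Product: 8 (R)-4-benzyl-3-[(2-methoxy-5-methylphenyl)acetyl]oxazolidin-2-one, via mixed pivalic anhydride 7 (not isolated)
Conditions: PivCl, Et3N, THF, −20 °C; then 6, LiCl, 23 °C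
Reagents that add atoms: none
Why: N-Acylation of the oxazolidinone through the mixed anhydride under LiCl/Et3N activation installs the chiral auxiliary on the arylacetyl unit.

Step 4
Reactants: 8 (R)-4-benzyl-3-[(2-methoxy-5-methylphenyl)acetyl]oxazolidin-2-one; 9 acrolein
Product: 12 (R)-4-benzyl-3-[(2R,3S)-3-hydroxy-2-(2-methoxy-5-methylphenyl)pent-4-enoyl]oxazolidin-2-one, via boron enolate 10 (not isolated), via boron aldolate 11 (not isolated)
Conditions: Bu2BOTf, i-Pr2NEt, CH2Cl2, −78 to 0 °C; then acrolein, −78 to 0 °C; pH 7 buffer, MeOH, H2O2, 0 °C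
Reagents that add atoms: none
Why: Evans syn aldol, in which the (Z)-boron enolate reacts through a chair transition state on the face away from the benzyl group of the (R)-auxiliary, sets C7 and C6 in the syn relation that later becomes the cis-fused lactone.

Step 5
Reactants: 12 aldol adduct
Product: 13 (2R,3S)-3-hydroxy-N-methoxy-2-(2-methoxy-5-methylphenyl)-N-methylpent-4-enamide
Conditions: MeNH(OMe)·HCl, AlMe3, CH2Cl2, −20 to 0 °C; aq. potassium sodium tartrate
Reagents that add atoms: N,O-dimethylhydroxylamine hydrochloride, CNOC.Cl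
Why: Aluminium-amide transamidation of the β-hydroxy imide, assisted by the free hydroxyl, releases the auxiliary and gives the Weinreb amide under conditions that do not enolise the α-aryl centre.

Step 6
Reactants: 13 Weinreb amide
Product: 14 (2R,3S)-3-[(tert-butyldimethylsilyl)oxy]-N-methoxy-2-(2-methoxy-5-methylphenyl)-N-methylpent-4-enamide
Conditions: TBSOTf, 2,6-lutidine, CH2Cl2, −78 to 0 °C
Reagents that add atoms: tert-butyldimethylsilyl triflate, CC(C)(C)[Si](C)(C)OS(=O)(=O)C(F)(F)F
Why: Silylation of the secondary allylic alcohol blocks retro-aldol cleavage during the two carbonyl additions that follow.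

Step 7
Reactants: 14 silylated Weinreb amide
Product: 15 (3R,4S)-1-(benzyloxy)-4-[(tert-butyldimethylsilyl)oxy]-3-(2-methoxy-5-methylphenyl)hex-5-en-2-one
Conditions: Bu3SnCH2OBn, n-BuLi, THF, −78 °C; then 14, −78 °C; AcOH, −78 °C
Reagents that add atoms: tributyl[(benzyloxy)methyl]stannane, CCCC[Sn](CCCC)(CCCC)COCc1ccccc1
Why: Tin–lithium exchange gives (benzyloxy)methyllithium, which adds once to the Weinreb amide (the N-methoxy group prevents over-addition) and so brings in C12, while the cold acidic quench protects the α-aryl ketone from epimerisation.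

Step 8
Reactants: 15 α-aryl ketone
Product: 17 (3S,4R)-5-[(benzyloxy)methyl]-4-(2-methoxy-5-methylphenyl)hexa-1,5-dien-3-ol, via β-hydroxysilane 16 (not isolated)
Conditions: Me3SiCH2Li, CeCl3, THF, −78 °C; then aq. HF, MeCN, 0 to 23 °C
Reagents that add atoms: (trimethylsilyl)methyllithium, [Li]C[Si](C)(C)C
Why: Peterson olefination with the non-basic organocerium reagent methylenates the enolisable ketone (C11=C13), and the HF that triggers the elimination also frees the C6 hydroxyl.

Step 9
Reactants: 17 aryl dienol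
Product: 18 (3R,4S)-3-(2-methoxy-5-methylcyclohexa-1,4-dien-1-yl)-2-methylidenehex-5-ene-1,4-diol
Conditions: Li, NH3 (l), THF, t-BuOH, −78 to −33 °C; NH4Cl
Reagents that add atoms: none
Why: Birch reduction leaves the two ring double bonds on the donor-substituted carbons (enol ether C3=C8 and C1=C10), cleaves the benzyl ether in the same operation, and spares the isolated alkenes, whose allylic oxygens are present as alkoxides.

Step 10
Reactants: 18 diene diol
Product: 19 (3R,4S)-1,4-bis[(tert-butyldimethylsilyl)oxy]-3-(2-methoxy-5-methylcyclohexa-1,4-dien-1-yl)-2-methylidenehex-5-ene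
Conditions: TBSCl, imidazole, DMF, 23 °C
Reagents that add atoms: tert-butyldimethylsilyl chloride, CC(C)(C)[Si](C)(C)Cl
Why: Imidazole-buffered silylation protects O6 and O12 without hydrolysing the acid-labile enol ether.

Step 11
Reactants: 19 bis-silyl ether
Product: 21 (2R)-2-[(3S,4S)-4-[(tert-butyldimethylsilyl)oxy]-2-{[(tert-butyldimethylsilyl)oxy]methyl}hexa-1,5-dien-3-yl]-2-hydroxy-4-methylcyclohex-4-en-1-one, via methoxy epoxide 20 (not isolated)
Conditions: dimethyldioxirane, acetone–CH2Cl2, −78 °C; then wet silica gel, 0 °C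
Reagents that add atoms: dimethyldioxirane, CC1(C)OO1; water, O
Why: Rubottom-type oxidation, in which the tetrasubstituted enol ether (by far the most electron-rich alkene) is epoxidised on the face opposite the silyloxy-bearing C6 branch with C7–H eclipsing the double bond, gives after hydrolysis of the methoxy epoxide the tertiary C8 carbinol next to the C3 ketone.

Step 12
Reactants: 21 ketol
Product: 22 trimethylsilyl ether of 21
Conditions: N-(trimethylsilyl)imidazole, CH2Cl2, 23 °C
Reagents that add atoms: N-(trimethylsilyl)imidazole, C[Si](C)(C)n1ccnc1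
Why: Neutral silylation of the tertiary hydroxyl removes the chelating OH and leaves a small axial silyloxy group to steer the next addition.

Step 13
Reactants: 23 2-bromoprop-2-en-1-ol
Product: 24 1-{[(2-bromoprop-2-en-1-yl)oxy]methyl}-4-methoxybenzene
Conditions: NaH, 4-methoxybenzyl chloride, Bu4NI (cat.), THF, 0 to 23 °C
Reagents that add atoms: 4-methoxybenzyl chloride, COc1ccc(CCl)cc1
Why: Williamson etherification gives the C4/C15 building block with its hydroxyl masked as a PMB ether, which is orthogonal to the silyl ethers.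

Step 14
Reactants: 22 silylated ketol; 24 2-bromoallyl PMB ether
Product: 28 (1S,2R)-2-[(3S,4S)-4-[(tert-butyldimethylsilyl)oxy]-2-{[(tert-butyldimethylsilyl)oxy]methyl}hexa-1,5-dien-3-yl]-1-{3-[(4-methoxybenzyl)oxy]prop-1-en-2-yl}-4-methylcyclohex-4-ene-1,2-diol, via vinyllithium 25 (not isolated), via vinylcerium reagent 26 (not isolated), via silyl ether adduct 27 (not isolated)
Conditions: 24, t-BuLi, Et2O, −78 °C; CeCl3, THF, −78 °C; then 22, −78 °C; H2O; then K2CO3, MeOH, 23 °C
Reagents that add atoms: none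
Why: 1,2-Addition of the organocerium reagent (no enolisation at the doubly activated C2) occurs anti to the axial C8 silyloxy group (Felkin–Anh, axial attack with the C7 branch equatorial), so that methanolysis of the trimethylsilyl ether gives the cis-3,8-diol with the C4 and C7 arms cis.

Step 15
Reactants: 28 cis-diol tetraene
Product: 29 (3S,4S,4aR,8aS)-3-[(tert-butyldimethylsilyl)oxy]-4-{3-[(tert-butyldimethylsilyl)oxy]prop-1-en-2-yl}-1-{[(4-methoxybenzyl)oxy]methyl}-6-methyl-3,4,4a,5,8,8a-hexahydronaphthalene-4a,8a-diol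
Conditions: second-generation Grubbs catalyst RuCl2(=CHPh)(PCy3)(H2IMes) (5 mol%), toluene, 80 °C
Reagents that add atoms: none
Why: Ring-closing metathesis between the C5 vinyl group and the C4 methylidene closes ring A as a trisubstituted cyclohexene (C4=C5 necessarily cis) on the cis-disposed arms of ring B, giving the cis-fused decalin because no other alkene pair can form an unstrained ring.

Step 16
Reactants: 29 cis-decalin-3,8-diol
Product: 31 (1(10)Z,4Z,6S,7S)-6,12-bis[(tert-butyldimethylsilyl)oxy]-15-[(4-methoxybenzyl)oxy]germacra-1(10),4,11(13)-triene-3,8-dione, via cyclic lead diolate 30 (not isolated)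
Conditions: Pb(OAc)4, pyridine, CH2Cl2, −20 to 0 °C; cold filtration through Celite; used at once
Reagents that add atoms: none
Why: The cis-diol displaces two acetates from tetravalent lead to give the five-membered cyclic diolate 30, which fragments in a concerted two-electron process to two carbonyl groups and Pb(OAc)2 (Criegee glycol cleavage, long established for ring-fusion diols of bicyclic systems giving medium-ring diketones). No bond is formed: the ten-membered ring arises by scission of the C3–C8 bond shared by rings A and B, a ring expansion by fragmentation rather than a cyclisation. No stereocentre is created, those at C3 and C8 are erased, and C6 and C7 are untouched because the medium is cold and only weakly basic. The C1=C10 and C4=C5 double bonds keep the cis geometry imposed by their six-membered rings, which is the geometry of the target. The step needs chemoselectivity for the glycol over the three alkenes, the PMB ether and the silyl ethers, and the gauche, cis arrangement of the two tertiary hydroxyls secures it by letting the cyclic ester form far faster than any allylic acetoxylation. The β,γ-unsaturated 1,6-diketone is not stored but reduced directly, since it could otherwise conjugate or close transannularly.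

Step 17
Reactants: 31 diketone
Product: 32 (1(10)Z,3S,4Z,6S,7S)-6,12-bis[(tert-butyldimethylsilyl)oxy]-3-hydroxy-15-[(4-methoxybenzyl)oxy]germacra-1(10),4,11(13)-trien-8-one
Conditions: (R)-Me-CBS oxazaborolidine [(R)-1-methyl-3,3-diphenyltetrahydro-1H,3H-pyrrolo[1,2-c][1,3,2]oxazaborole], catecholborane, toluene–CH2Cl2, −78 °C; MeOH, then pH 7 buffer
Reagents that add atoms: none
Why: Corey–Bakshi–Shibata reduction, in which the conjugated C3 carbonyl binds the oxazaborolidine with the alkenyl group as the large substituent, gives the (3S)-allylic alcohol by 1,2-reduction under catalyst control while the hindered α-branched C8 ketone is left at this temperature.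

Step 18
Reactants: 32 hydroxy ketone
Product: 33 3-acetate of 32
Conditions: Ac2O, pyridine, DMAP (cat.), CH2Cl2, 0 °C
Reagents that add atoms: acetic anhydride, CC(=O)OC(C)=O
Why: Acetylation of the only free hydroxyl fixes the C3 acetate before a second hydroxyl exists, so no site selection is needed.

Step 19
Reactants: 33 acetoxy ketone
Product: 34 (1(10)Z,3S,4Z,6S,7R,8R)-3-acetoxy-6,12-bis[(tert-butyldimethylsilyl)oxy]-15-[(4-methoxybenzyl)oxy]germacra-1(10),4,11(13)-trien-8-ol
Conditions: (S)-Me-CBS oxazaborolidine (enantiomer of the step 17 reagent), catecholborane, toluene, −40 to −20 °C; MeOH, then pH 7 buffer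
Reagents that add atoms: none
Why: Corey–Bakshi–Shibata reduction with the antipodal catalyst (branched C7 as the large substituent) delivers hydride to the same face that Felkin–Anh attack anti to the C7–C6 ring bond prefers, giving the (8R)-alcohol cis to the C7 side chain.

Step 20
Reactants: 34 homoallylic alcohol
Product: 35 (1R,3S,4Z,6S,7R,8R,10S)-3-acetoxy-1,10-epoxy-6,12-bis[(tert-butyldimethylsilyl)oxy]-15-[(4-methoxybenzyl)oxy]germacra-4,11(13)-dien-8-ol
Conditions: VO(acac)2 (cat.), t-BuOOH, CH2Cl2, 0 to 23 °C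
Reagents that add atoms: tert-butyl hydroperoxide, CC(C)(C)OO
Why: Hydroxyl-directed epoxidation, in which the vanadium alkoxide of the homoallylic C8–OH delivers oxygen to the near face of the electron-rich trisubstituted C1=C10 alkene, should give the cis-epoxide on the side of O8, the acetate at C3 preventing direction to C4=C5 and the allylic silyloxy group deactivating C11=C13.

Step 21
Reactants: 35 epoxy alcohol
Product: 36 8-methacrylate of 35
Conditions: methacrylic anhydride, Et3N, DMAP, CH2Cl2, 23 °C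
Reagents that add atoms: methacrylic anhydride, C=C(C)C(=O)OC(=O)C(C)=C
Why: DMAP-catalysed acylation of the hindered secondary C8 alcohol (retention) installs the methacrylate before O6 is freed, so that the lactone can later close only onto O6.

Step 22
Reactants: 36 bis-silyl ether
Product: 37 (1R,3S,4Z,6S,7S,8R,10S)-3-acetoxy-1,10-epoxy-6,12-dihydroxy-15-[(4-methoxybenzyl)oxy]germacra-4,11(13)-dien-8-yl methacrylate
Conditions: HF·pyridine, pyridine, THF, 0 to 23 °C
Reagents that add atoms: none
Why: Pyridine-buffered fluoride cleaves both silyl ethers under weakly acidic conditions that avoid acyl migration to O6 and spare the epoxide, the esters and the PMB ether.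

Step 23
Reactants: 37 diol
Product: 40 15-O-(4-methoxybenzyl) ether of the target, via hydroxy enal 38 (not isolated), via lactol 39 (not isolated)
Conditions: TEMPO (cat.), PhI(OAc)2, CH2Cl2, 23 °C
Reagents that add atoms: none
Why: Oxoammonium oxidation selects the primary allylic C12 alcohol, the enal is trapped by the cis C6 hydroxyl as a five-membered lactol, and further oxidation gives the α-methylene γ-lactone (oxidative lactonisation of a 1,4-diol).

Step 24
Reactants: 40 PMB ether
Product: 41 (1R,3S,4Z,6S,7R,8R,10S)-3-acetoxy-1,10-epoxy-15-hydroxy-8-(methacryloyloxy)germacra-4,11(13)-dien-12,6-olide (CNP0319155.2)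
Conditions: DDQ, CH2Cl2–pH 7 buffer, 0 to 23 °C
Reagents that add atoms: none
Why: Oxidative PMB cleavage (hydride abstraction from the electron-rich benzylic position, then hydrolysis) frees the C15 hydroxyl without affecting the α-methylene lactone, methacrylate, acetate or epoxide.

**Compound list**

1 | 4-methylanisole | COc1ccc(C)cc1 | starting material
2 | 2-lithio-4-methylanisole | COc1ccc(C)cc1[Li] | intermediate
3 | 2-(2-methoxy-5-methylphenyl)ethan-1-ol | COc1ccc(C)cc1CCO | intermediate
4 | (2-methoxy-5-methylphenyl)acetaldehyde | COc1ccc(C)cc1CC=O | intermediate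
5 | (2-methoxy-5-methylphenyl)acetic acid | COc1ccc(C)cc1CC(=O)O | intermediate
6 | (R)-4-benzyloxazolidin-2-one | O=C1N[C@H](Cc2ccccc2)CO1 | starting material
7 | (2-methoxy-5-methylphenyl)acetic pivalic anhydride | COc1ccc(C)cc1CC(=O)OC(=O)C(C)(C)C | intermediate
8 | (R)-4-benzyl-3-[(2-methoxy-5-methylphenyl)acetyl]oxazolidin-2-one | COc1ccc(C)cc1CC(=O)N1[C@H](Cc2ccccc2)COC1=O | intermediate
9 | acrolein | C=CC=O | starting material
10 | dibutylboron (Z)-enolate of 8 | CCCCB(CCCC)O/C(=C\c1cc(C)ccc1OC)N1[C@H](Cc2ccccc2)COC1=O | intermediate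
11 | dibutylboron aldolate of 12 | C=C[C@H](OB(CCCC)CCCC)[C@@H](c1cc(C)ccc1OC)C(=O)N1[C@H](Cc2ccccc2)COC1=O | intermediate
12 | (R)-4-benzyl-3-[(2R,3S)-3-hydroxy-2-(2-methoxy-5-methylphenyl)pent-4-enoyl]oxazolidin-2-one | C=C[C@H](O)[C@@H](c1cc(C)ccc1OC)C(=O)N1[C@H](Cc2ccccc2)COC1=O | intermediate
13 | (2R,3S)-3-hydroxy-N-methoxy-2-(2-methoxy-5-methylphenyl)-N-methylpent-4-enamide | C=C[C@H](O)[C@@H](c1cc(C)ccc1OC)C(=O)N(C)OC | intermediate
14 | (2R,3S)-3-[(tert-butyldimethylsilyl)oxy]-N-methoxy-2-(2-methoxy-5-methylphenyl)-N-methylpent-4-enamide | C=C[C@H](O[Si](C)(C)C(C)(C)C)[C@@H](c1cc(C)ccc1OC)C(=O)N(C)OC | intermediate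
15 | (3R,4S)-1-(benzyloxy)-4-[(tert-butyldimethylsilyl)oxy]-3-(2-methoxy-5-methylphenyl)hex-5-en-2-one | C=C[C@H](O[Si](C)(C)C(C)(C)C)[C@@H](c1cc(C)ccc1OC)C(=O)COCc1ccccc1 | intermediate
16 | (3R,4S)-1-(benzyloxy)-4-[(tert-butyldimethylsilyl)oxy]-3-(2-methoxy-5-methylphenyl)-2-[(trimethylsilyl)methyl]hex-5-en-2-ol (both C2 epimers) | C=C[C@H](O[Si](C)(C)C(C)(C)C)[C@@H](c1cc(C)ccc1OC)C(O)(C[Si](C)(C)C)COCc1ccccc1 | intermediate
17 | (3S,4R)-5-[(benzyloxy)methyl]-4-(2-methoxy-5-methylphenyl)hexa-1,5-dien-3-ol | C=C[C@H](O)[C@@H](c1cc(C)ccc1OC)C(=C)COCc1ccccc1 | intermediate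
18 | (3R,4S)-3-(2-methoxy-5-methylcyclohexa-1,4-dien-1-yl)-2-methylidenehex-5-ene-1,4-diol | C=C[C@H](O)[C@@H](C1=C(OC)CC=C(C)C1)C(=C)CO | intermediate
19 | (3R,4S)-1,4-bis[(tert-butyldimethylsilyl)oxy]-3-(2-methoxy-5-methylcyclohexa-1,4-dien-1-yl)-2-methylidenehex-5-ene | C=C[C@H](O[Si](C)(C)C(C)(C)C)[C@@H](C1=C(OC)CC=C(C)C1)C(=C)CO[Si](C)(C)C(C)(C)C | intermediate
20 | methoxy epoxide of 19 (1-methoxy-7-oxabicyclo[4.1.0]hept-3-ene, epoxide oxygen on the ring face turned toward the C11 branch) | C=C[C@H](O[Si](C)(C)C(C)(C)C)[C@@H]([C@]12CC(C)=CC[C@@]1(OC)O2)C(=C)CO[Si](C)(C)C(C)(C)C | intermediate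
21 | (2R)-2-[(3S,4S)-4-[(tert-butyldimethylsilyl)oxy]-2-{[(tert-butyldimethylsilyl)oxy]methyl}hexa-1,5-dien-3-yl]-2-hydroxy-4-methylcyclohex-4-en-1-one | C=C[C@H](O[Si](C)(C)C(C)(C)C)[C@@H]([C@]1(O)CC(C)=CCC1=O)C(=C)CO[Si](C)(C)C(C)(C)C | intermediate
22 | trimethylsilyl ether of 21 | C=C[C@H](O[Si](C)(C)C(C)(C)C)[C@@H]([C@]1(O[Si](C)(C)C)CC(C)=CCC1=O)C(=C)CO[Si](C)(C)C(C)(C)C | intermediate
23 | 2-bromoprop-2-en-1-ol | OCC(Br)=C | starting material
24 | 1-{[(2-bromoprop-2-en-1-yl)oxy]methyl}-4-methoxybenzene | C=C(Br)COCc1ccc(OC)cc1 | intermediate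
25 | 3-[(4-methoxybenzyl)oxy]prop-1-en-2-yllithium | [Li]C(=C)COCc1ccc(OC)cc1 | intermediate
26 | dichloro{3-[(4-methoxybenzyl)oxy]prop-1-en-2-yl}cerium | Cl[Ce](Cl)C(=C)COCc1ccc(OC)cc1 | intermediate
27 | C8 trimethylsilyl ether of 28 | C=C[C@H](O[Si](C)(C)C(C)(C)C)[C@@H]([C@]1(O[Si](C)(C)C)CC(C)=CC[C@]1(O)C(=C)COCc2ccc(OC)cc2)C(=C)CO[Si](C)(C)C(C)(C)C | intermediate
28 | (1S,2R)-2-[(3S,4S)-4-[(tert-butyldimethylsilyl)oxy]-2-{[(tert-butyldimethylsilyl)oxy]methyl}hexa-1,5-dien-3-yl]-1-{3-[(4-methoxybenzyl)oxy]prop-1-en-2-yl}-4-methylcyclohex-4-ene-1,2-diol | C=C[C@H](O[Si](C)(C)C(C)(C)C)[C@@H]([C@]1(O)CC(C)=CC[C@]1(O)C(=C)COCc2ccc(OC)cc2)C(=C)CO[Si](C)(C)C(C)(C)C | intermediate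
29 | (3S,4S,4aR,8aS)-3-[(tert-butyldimethylsilyl)oxy]-4-{3-[(tert-butyldimethylsilyl)oxy]prop-1-en-2-yl}-1-{[(4-methoxybenzyl)oxy]methyl}-6-methyl-3,4,4a,5,8,8a-hexahydronaphthalene-4a,8a-diol (cis-decalin-3,8-diol; germacrane descriptors 3S,6S,7S,8R) | O[C@]12CC=C(C)C[C@@]1(O)[C@@H](C(=C)CO[Si](C)(C)C(C)(C)C)[C@@H](O[Si](C)(C)C(C)(C)C)C=C2COCc3ccc(OC)cc3 | intermediate
30 | cyclic diacetoxylead diolate of 29 (O3–Pb–O8 five-membered ring) | CC(=O)O[Pb]1(OC(C)=O)O[C@]23CC=C(C)C[C@@]2(O1)[C@@H](C(=C)CO[Si](C)(C)C(C)(C)C)[C@@H](O[Si](C)(C)C(C)(C)C)C=C3COCc4ccc(OC)cc4 | intermediate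
31 | (1(10)Z,4Z,6S,7S)-6,12-bis[(tert-butyldimethylsilyl)oxy]-15-[(4-methoxybenzyl)oxy]germacra-1(10),4,11(13)-triene-3,8-dione | O=C1C/C(C)=C\CC(=O)/C(COCc2ccc(OC)cc2)=C\[C@H](O[Si](C)(C)C(C)(C)C)[C@@H]1C(=C)CO[Si](C)(C)C(C)(C)C | intermediate
32 | (1(10)Z,3S,4Z,6S,7S)-6,12-bis[(tert-butyldimethylsilyl)oxy]-3-hydroxy-15-[(4-methoxybenzyl)oxy]germacra-1(10),4,11(13)-trien-8-one | O=C1C/C(C)=C\C[C@H](O)/C(COCc2ccc(OC)cc2)=C\[C@H](O[Si](C)(C)C(C)(C)C)[C@@H]1C(=C)CO[Si](C)(C)C(C)(C)C | intermediate
33 | (1(10)Z,3S,4Z,6S,7S)-3-acetoxy-6,12-bis[(tert-butyldimethylsilyl)oxy]-15-[(4-methoxybenzyl)oxy]germacra-1(10),4,11(13)-trien-8-one | O=C1C/C(C)=C\C[C@H](OC(C)=O)/C(COCc2ccc(OC)cc2)=C\[C@H](O[Si](C)(C)C(C)(C)C)[C@@H]1C(=C)CO[Si](C)(C)C(C)(C)C | intermediate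
34 | (1(10)Z,3S,4Z,6S,7R,8R)-3-acetoxy-6,12-bis[(tert-butyldimethylsilyl)oxy]-15-[(4-methoxybenzyl)oxy]germacra-1(10),4,11(13)-trien-8-ol | O[C@@H]1C/C(C)=C\C[C@H](OC(C)=O)/C(COCc2ccc(OC)cc2)=C\[C@H](O[Si](C)(C)C(C)(C)C)[C@@H]1C(=C)CO[Si](C)(C)C(C)(C)C | intermediate
35 | (1R,3S,4Z,6S,7R,8R,10S)-3-acetoxy-1,10-epoxy-6,12-bis[(tert-butyldimethylsilyl)oxy]-15-[(4-methoxybenzyl)oxy]germacra-4,11(13)-dien-8-ol | O[C@@H]1C[C@]2(C)O[C@@H]2C[C@H](OC(C)=O)/C(COCc3ccc(OC)cc3)=C\[C@H](O[Si](C)(C)C(C)(C)C)[C@@H]1C(=C)CO[Si](C)(C)C(C)(C)C | intermediate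
36 | (1R,3S,4Z,6S,7R,8R,10S)-3-acetoxy-1,10-epoxy-6,12-bis[(tert-butyldimethylsilyl)oxy]-15-[(4-methoxybenzyl)oxy]germacra-4,11(13)-dien-8-yl methacrylate | C=C(C)C(=O)O[C@@H]1C[C@]2(C)O[C@@H]2C[C@H](OC(C)=O)/C(COCc3ccc(OC)cc3)=C\[C@H](O[Si](C)(C)C(C)(C)C)[C@@H]1C(=C)CO[Si](C)(C)C(C)(C)C | intermediate
37 | (1R,3S,4Z,6S,7S,8R,10S)-3-acetoxy-1,10-epoxy-6,12-dihydroxy-15-[(4-methoxybenzyl)oxy]germacra-4,11(13)-dien-8-yl methacrylate | C=C(C)C(=O)O[C@@H]1C[C@]2(C)O[C@@H]2C[C@H](OC(C)=O)/C(COCc3ccc(OC)cc3)=C\[C@H](O)[C@@H]1C(=C)CO | intermediate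
38 | 12-aldehyde of 37 (6-hydroxy-12-oxo compound) | C=C(C)C(=O)O[C@@H]1C[C@]2(C)O[C@@H]2C[C@H](OC(C)=O)/C(COCc3ccc(OC)cc3)=C\[C@H](O)[C@@H]1C(=C)C=O | intermediate
39 | 12,6-lactol of 38 (both C12 epimers) | C=C(C)C(=O)O[C@@H]1C[C@]2(C)O[C@@H]2C[C@H](OC(C)=O)/C(COCc3ccc(OC)cc3)=C\[C@@H]2OC(O)C(=C)[C@@H]21 | intermediate
40 | (1R,3S,4Z,6S,7R,8R,10S)-3-acetoxy-1,10-epoxy-15-[(4-methoxybenzyl)oxy]-8-(methacryloyloxy)germacra-4,11(13)-dien-12,6-olide | C=C(C)C(=O)O[C@@H]1C[C@]2(C)O[C@@H]2C[C@H](OC(C)=O)/C(COCc3ccc(OC)cc3)=C\[C@@H]2OC(=O)C(=C)[C@@H]21 | intermediate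
41 | (1R,3S,4Z,6S,7R,8R,10S)-3-acetoxy-1,10-epoxy-15-hydroxy-8-(methacryloyloxy)germacra-4,11(13)-dien-12,6-olide (CNP0319155.2) | C=C(C)C(=O)O[C@@H]1C[C@]2(C)O[C@@H]2C[C@H](OC(C)=O)/C(CO)=C\[C@@H]2OC(=O)C(=C)[C@@H]21 | target

**Step count and risks**

Total step count: 24. Longest linear sequence: 23 steps (steps 1–12 and 14–24; step 13 is a one-step side branch).

Steps most likely to fail:

Step 14. The alkoxy-substituted vinyllithium may be lost by β-elimination to allene before it adds, the hindered ketone may be enolised instead of attacked, or attack may occur in part syn to the silyloxy group. Fallback, setting out from 22: 2-bromoprop-2-en-1-ol 23 is converted without protection (t-BuLi, 3 equiv, Et2O, −78 to 0 °C) into lithium 2-lithioprop-2-en-1-olate F1, whose alkoxide cannot leave. F1 is added to 22 in THF in the presence of LaCl3·2LiCl at −78 °C to give the silyl ether adduct F2. Methanolysis (K2CO3, MeOH) gives the triol F3. Etherification of its only primary hydroxyl (NaH, 1 equiv, 4-methoxybenzyl chloride, THF) returns to 28.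

Step 17. The 1,6-diketone may drift into conjugation or close by transannular aldol reaction before the cold, catalyst-bound reduction is complete, and the catalyst may fail to distinguish the two carbonyl groups. Fallback, setting out from 31: both carbonyls are reduced in one fast operation with the (S)-oxazaborolidine and BH3·SMe2 (THF, −40 °C, borane added slowly so that alkene hydroboration does not compete). This is matched at C8 and gives the (3R,8R)-diol F4. A Mitsunobu reaction (PPh3, diisopropyl azodicarboxylate, AcOH, toluene, 0 °C) then esterifies the less hindered allylic C3 carbinol with inversion, and the route is rejoined at 34.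

Step 20. Oxygen may be delivered to the wrong face of C1=C10 if the ring conformer that presents the C8 hydroxyl to the required face is not the populated one, or to C11=C13, which is also homoallylic to O8. Fallback, setting out from 34: the alcohol is first acylated as in step 21 to the methacrylate F5. C1=C10 is then epoxidised under reagent control by a Shi epoxidation (fructose-derived ketone of the enantiomeric series chosen from the spiro transition-state model, Oxone (2KHSO5·KHSO4·K2SO4), K2CO3, MeCN–dimethoxymethane–buffer, 0 °C), which should leave the electron-poor and 1,1-disubstituted alkenes alone and returns to 36.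

Further compounds
F1 | step 14 | lithium 2-lithioprop-2-en-1-olate | [Li]OCC([Li])=C
F2 | step 14 | C8 trimethylsilyl ether of F3 | C=C[C@H](O[Si](C)(C)C(C)(C)C)[C@@H]([C@]1(O[Si](C)(C)C)CC(C)=CC[C@]1(O)C(=C)CO)C(=C)CO[Si](C)(C)C(C)(C)C
F3 | step 14 | (1S,2R)-2-[(3S,4S)-4-[(tert-butyldimethylsilyl)oxy]-2-{[(tert-butyldimethylsilyl)oxy]methyl}hexa-1,5-dien-3-yl]-1-(3-hydroxyprop-1-en-2-yl)-4-methylcyclohex-4-ene-1,2-diol | C=C[C@H](O[Si](C)(C)C(C)(C)C)[C@@H]([C@]1(O)CC(C)=CC[C@]1(O)C(=C)CO)C(=C)CO[Si](C)(C)C(C)(C)C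
F4 | step 17 | (1(10)Z,3R,4Z,6S,7R,8R)-6,12-bis[(tert-butyldimethylsilyl)oxy]-15-[(4-methoxybenzyl)oxy]germacra-1(10),4,11(13)-triene-3,8-diol | O[C@@H]1C/C(C)=C\C[C@@H](O)/C(COCc2ccc(OC)cc2)=C\[C@H](O[Si](C)(C)C(C)(C)C)[C@@H]1C(=C)CO[Si](C)(C)C(C)(C)C
F5 | step 20 | (1(10)Z,3S,4Z,6S,7R,8R)-3-acetoxy-6,12-bis[(tert-butyldimethylsilyl)oxy]-15-[(4-methoxybenzyl)oxy]germacra-1(10),4,11(13)-trien-8-yl methacrylate | C=C(C)C(=O)O[C@@H]1C/C(C)=C\C[C@H](OC(C)=O)/C(COCc2ccc(OC)cc2)=C\[C@H](O[Si](C)(C)C(C)(C)C)[C@@H]1C(=C)CO[Si](C)(C)C(C)(C)C
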